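The route rests on a hidden symmetry of the oxirane. Its quaternary carbon C2 carries the ring oxygen, the benzene ring and two CH2–O arms (ring carbon C3 and the acetoxymethyl carbon). Opening the C3–O bond in thought therefore gives an achiral 2-arylpropane-1,2,3-triol with enantiotopic hydroxymethyl groups. The key step tosylates one of these arms under a chiral copper bis(oxazoline) catalyst, which creates the only stereocentre and installs the leaving group for the later 3-exo-tet closure in one operation. Its precursor is the triol whose phenol and benzylic alcohol already carry their isobutyrates, built by adding an aryllithium to acetonide-protected dihydroxyacetone.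

Key step: step 6

Assumption: the sense of induction of the copper–Ph-BOX catalyst on this triol cannot be predicted with certainty; the (R,R) ligand is written, and the (S,S) antipode would be used instead if a trial run shows that the other arm is sulfonylated.

Step 1
Reactants: 1 methyl 4-bromo-3-hydroxybenzoate
Product: 2 2-bromo-5-(hydroxymethyl)phenol
Conditions: LiAlH4 (2 equiv), THF, 0 °C → rt; aq. Rochelle salt
Reagents that add atoms: none
Why: Hydride reduction of the methyl ester proceeds on the lithium phenoxide that forms first, and the aryl bromide is not touched by LiAlH4 at or below room temperature.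

Step 2
Reactants: 2 2-bromo-5-(hydroxymethyl)phenol
Product: 3 {[4-bromo-3-(triisopropylsilyloxy)phenyl]methoxy}triisopropylsilane
Conditions: TIPSCl (2.5 equiv), imidazole, DMAP (cat.), DMF, rt → 40 °C
Reagents that add atoms: triisopropylsilyl chloride, CC(C)[Si](Cl)(C(C)C)C(C)C
Why: Imidazole-promoted silylation caps both the phenol and the primary benzylic alcohol; the bulky triisopropylsilyl group is chosen because it withstands organolithium reagents and is the silyl group least prone to shift from oxygen to an ortho carbanion.

Step 3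
Reactants: 3 {[4-bromo-3-(triisopropylsilyloxy)phenyl]methoxy}triisopropylsilane; 4 2,2-dimethyl-1,3-dioxan-5-one
Product: 6 2,2-dimethyl-5-{2-(triisopropylsilyloxy)-4-[(triisopropylsilyloxy)methyl]phenyl}-1,3-dioxan-5-ol, via aryllithium 5 (not isolated)
Conditions: n-BuLi (1.05 equiv), THF, −78 °C, 20 min; then 4, −78 → −40 °C; aq. NH4Cl
Reagents that add atoms: none
Why: Bromine–lithium exchange followed by 1,2-addition of the aryllithium to the ketone should join the arene to the three-carbon unit, with the short exchange time at −78 °C holding back both retro-Brook silyl migration and enolisation of the ketone.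

Step 4
Reactants: 6 2,2-dimethyl-5-{2-(triisopropylsilyloxy)-4-[(triisopropylsilyloxy)methyl]phenyl}-1,3-dioxan-5-ol
Product: 8 [4-(5-hydroxy-2,2-dimethyl-1,3-dioxan-5-yl)-3-(isobutyryloxy)phenyl]methyl isobutyrate, via desilylated phenol diol 7 (not isolated)
Conditions: Bu4NF (2.3 equiv), THF, 0 °C → rt; then Et3N, (i-PrCO)2O (4 equiv), DMAP (cat.), 0 °C → rt
Reagents that add atoms: isobutyric anhydride, CC(C)C(=O)OC(=O)C(C)C
Why: One-pot fluoride desilylation and acylation should esterify the released phenoxide and primary benzylic alkoxide, while the tertiary hydroxyl, flanked by the dioxane ring and the ortho-substituted arene, is too hindered to react with the α-branched anhydride.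

Step 5
Reactants: 8 [4-(5-hydroxy-2,2-dimethyl-1,3-dioxan-5-yl)-3-(isobutyryloxy)phenyl]methyl isobutyrate
Product: 9 [3-(isobutyryloxy)-4-(1,2,3-trihydroxypropan-2-yl)phenyl]methyl isobutyrate
Conditions: AcOH–H2O (4:1), 40 °C
Reagents that add atoms: none
Why: Acid-catalysed hydrolysis of the six-membered isopropylidene ketal is much faster than hydrolysis of the two esters, and the tertiary benzylic hydroxyl should not ionise because the cation would be destabilised by two β-oxygen substituents and the ortho acyloxy group.

Step 6
Reactants: 9 [3-(isobutyryloxy)-4-(1,2,3-trihydroxypropan-2-yl)phenyl]methyl isobutyrate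
Product: 10 (2R)-2,3-dihydroxy-2-{2-(isobutyryloxy)-4-[(isobutyryloxy)methyl]phenyl}propyl 4-methylbenzenesulfonate
Conditions: TsCl (1.2 equiv), Cu(OTf)2 (10 mol%), (R,R)-Ph-BOX [2,2'-(propane-2,2-diyl)bis((4R)-4-phenyl-4,5-dihydrooxazole), 11 mol%], K2CO3 (1.5 equiv), CH2Cl2, 0 °C → rt
Reagents that add atoms: p-toluenesulfonyl chloride, Cc1ccc(cc1)S(Cl)(=O)=O
Why: The Cu(OTf)2–Ph-BOX complex (divalent copper) should bind the tertiary hydroxyl and one primary hydroxyl of 9 as a five-membered chelate, which acidifies the bound primary O–H enough for K2CO3 to remove it, and this copper alkoxide alone attacks TsCl to form the O–S bond. The closest known reaction type is the copper bis(oxazoline)-catalysed enantioselective monosulfonylation and monoacylation of meso 1,2-diols and 2-substituted glycerols, applied here to a new triol. No ring is closed in this step; the tosylated arm becomes the oxirane CH2 in step 8. The new quaternary stereocentre is controlled by the ligand: the two possible chelates are diastereomeric inside the C2-symmetric pocket, and the bulky ortho-acyloxyaryl group on the carbinol carbon is the substituent that the ligand phenyl groups push to one side. The step needs enantiotopic-group selectivity between the two hydroxymethyl arms, mono- over bis-sulfonylation and primary over tertiary oxygen; the tertiary hydroxyl as chelation anchor and the slower second tosylation secure these, and any minor enantiomer of 10 still has its fast-reacting arm free and is consumed to the bis-tosylate, which should raise the enantiomeric purity. The insoluble weak base should leave the aryl and benzylic isobutyrates in place.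

Step 7
Reactants: 10 (2R)-2,3-dihydroxy-2-{2-(isobutyryloxy)-4-[(isobutyryloxy)methyl]phenyl}propyl 4-methylbenzenesulfonate
Product: 11 (2R)-2-hydroxy-2-{2-(isobutyryloxy)-4-[(isobutyryloxy)methyl]phenyl}-3-(tosyloxy)propyl acetate
Conditions: Ac2O (1.3 equiv), pyridine, CH2Cl2, 0 °C
Reagents that add atoms: acetic anhydride, CC(=O)OC(C)=O
Why: Acetylation of a primary alcohol with Ac2O and pyridine is far faster than that of the hindered tertiary carbinol, so only the remaining hydroxymethyl arm is esterified, no bond to the stereocentre is touched, and isolating 11 gives a point at which enantiomeric purity can be checked and raised by crystallisation.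

Step 8
Reactants: 11 (2R)-2-hydroxy-2-{2-(isobutyryloxy)-4-[(isobutyryloxy)methyl]phenyl}-3-(tosyloxy)propyl acetate
Product: 12 {(2S)-2-[2-(isobutyryloxy)-4-(isobutyryloxymethyl)phenyl]oxiran-2-yl}methyl acetate
Conditions: DBU (1.5 equiv), CH2Cl2, 0 °C → rt
Reagents that add atoms: none
Why: Intramolecular Williamson etherification, in which the DBU-activated tertiary hydroxyl displaces the primary tosylate by 3-exo-tet closure helped by the gem-disubstituent effect of the fully substituted carbon; the configuration is retained because no bond to the stereocentre breaks, and the descriptor changes from R to S only through the change in ligand priorities.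

Compound list
1 | methyl 4-bromo-3-hydroxybenzoate | COC(=O)c1ccc(Br)c(O)c1 | starting material
2 | 2-bromo-5-(hydroxymethyl)phenol | OCc1ccc(Br)c(O)c1 | intermediate
3 | {[4-bromo-3-(triisopropylsilyloxy)phenyl]methoxy}triisopropylsilane | CC(C)[Si](OCc1ccc(Br)c(O[Si](C(C)C)(C(C)C)C(C)C)c1)(C(C)C)C(C)C | intermediate
4 | 2,2-dimethyl-1,3-dioxan-5-one | CC1(C)OCC(=O)CO1 | starting material
5 | {2-(triisopropylsilyloxy)-4-[(triisopropylsilyloxy)methyl]phenyl}lithium | [Li]c1ccc(CO[Si](C(C)C)(C(C)C)C(C)C)cc1O[Si](C(C)C)(C(C)C)C(C)C | intermediate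
6 | 2,2-dimethyl-5-{2-(triisopropylsilyloxy)-4-[(triisopropylsilyloxy)methyl]phenyl}-1,3-dioxan-5-ol | CC1(C)OCC(O)(c2ccc(CO[Si](C(C)C)(C(C)C)C(C)C)cc2O[Si](C(C)C)(C(C)C)C(C)C)CO1 | intermediate
7 | 5-[2-hydroxy-4-(hydroxymethyl)phenyl]-2,2-dimethyl-1,3-dioxan-5-ol | CC1(C)OCC(O)(c2ccc(CO)cc2O)CO1 | intermediate
8 | [4-(5-hydroxy-2,2-dimethyl-1,3-dioxan-5-yl)-3-(isobutyryloxy)phenyl]methyl isobutyrate | CC(C)C(=O)OCc1ccc(C2(O)COC(C)(C)OC2)c(OC(=O)C(C)C)c1 | intermediate
9 | [3-(isobutyryloxy)-4-(1,2,3-trihydroxypropan-2-yl)phenyl]methyl isobutyrate | CC(C)C(=O)OCc1ccc(C(O)(CO)CO)c(OC(=O)C(C)C)c1 | intermediate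
10 | (2R)-2,3-dihydroxy-2-{2-(isobutyryloxy)-4-[(isobutyryloxy)methyl]phenyl}propyl 4-methylbenzenesulfonate | OC[C@@](O)(COS(=O)(=O)c1ccc(C)cc1)c1ccc(COC(=O)C(C)C)cc1OC(=O)C(C)C | intermediate
11 | (2R)-2-hydroxy-2-{2-(isobutyryloxy)-4-[(isobutyryloxy)methyl]phenyl}-3-(tosyloxy)propyl acetate | CC(=O)OC[C@@](O)(COS(=O)(=O)c1ccc(C)cc1)c1ccc(COC(=O)C(C)C)cc1OC(=O)C(C)C | intermediate
12 | {(2S)-2-[2-(isobutyryloxy)-4-(isobutyryloxymethyl)phenyl]oxiran-2-yl}methyl acetate | CC(=O)OC[C@]1(c2ccc(COC(=O)C(C)C)cc2OC(=O)C(C)C)CO1 | target

Total step count: 8. Longest linear sequence: 8 steps (1 to 12; ketone 4 is bought).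

Steps most likely to fail

Step 6. The chiral copper complex may discriminate poorly between the two enantiotopic arms of this ortho-acyloxyaryl triol, or the mono-tosylate may be over-sulfonylated before useful conversion is reached. The fallback sets out from 9 and lets an enzyme make the same enantiotopic-group choice by acylation. Lipase-catalysed transesterification (immobilised Burkholderia cepacia lipase or Candida antarctica lipase B, vinyl acetate, t-BuOMe, rt; the α-branched isobutyrates are poor lipase substrates) should give (2S)-2,3-dihydroxy-2-{2-(isobutyryloxy)-4-[(isobutyryloxy)methyl]phenyl}propyl acetate F1, the enzyme being selected by screening for this enantiomer. F1 is kept cold to avoid acetyl migration between the primary oxygens and is tosylated at once on the remaining primary hydroxyl (TsCl, Et3N, Bu2SnO cat., CH2Cl2, 0 °C), which comes back to the route at 11.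

Step 3. The ortho-silyloxy aryllithium may undergo 1,3 migration of silicon from oxygen to carbon, or may deprotonate the enolisable ketone instead of adding to it. The fallback sets out from 1 and replaces the phenol silyl ether with a benzyl ether. O-Benzylation (BnBr, K2CO3, DMF) gives methyl 3-(benzyloxy)-4-bromobenzoate F2, DIBAL-H reduction gives [3-(benzyloxy)-4-bromophenyl]methanol F3, and TIPSCl with imidazole gives {[3-(benzyloxy)-4-bromophenyl]methoxy}triisopropylsilane F4. Bromine–lithium exchange (n-BuLi, THF, −78 °C) gives {2-(benzyloxy)-4-[(triisopropylsilyloxy)methyl]phenyl}lithium F5, which has no migrating group and is stabilised by the ortho ether oxygen. Its addition to 4 (after transmetalation with anhydrous CeCl3 if enolisation persists) gives 5-{2-(benzyloxy)-4-[(triisopropylsilyloxy)methyl]phenyl}-2,2-dimethyl-1,3-dioxan-5-ol F6. Hydrogenolysis (H2, Pd/C, EtOAc), carried out before any benzylic ester is present, gives 5-{2-hydroxy-4-[(triisopropylsilyloxy)methyl]phenyl}-2,2-dimethyl-1,3-dioxan-5-ol F7. The conditions of step 4 then convert F7 through 7 into 8, where the fallback comes back to the route.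

Step 8. The ortho isobutyryl group may transfer from the phenol oxygen to the tertiary alkoxide through a six-membered transition state faster than the ring closes, and the freed phenoxide would then attack the tosylate arm. The fallback sets out from 6 and postpones both isobutyrates until after the oxirane exists. Acetonide hydrolysis with the silyl ethers retained (AcOH–THF–H2O, rt) gives 2-{2-(triisopropylsilyloxy)-4-[(triisopropylsilyloxy)methyl]phenyl}propane-1,2,3-triol F8. The monotosylation of step 6 then gives (2R)-2,3-dihydroxy-2-{2-(triisopropylsilyloxy)-4-[(triisopropylsilyloxy)methyl]phenyl}propyl 4-methylbenzenesulfonate F9. Acetylation as in step 7 gives (2R)-2-hydroxy-3-(tosyloxy)-2-{2-(triisopropylsilyloxy)-4-[(triisopropylsilyloxy)methyl]phenyl}propyl acetate F10. DBU closure, now with no acyl group on the phenol oxygen, gives {(2S)-2-{2-(triisopropylsilyloxy)-4-[(triisopropylsilyloxy)methyl]phenyl}oxiran-2-yl}methyl acetate F11. Finally Bu4NF is added slowly to F11 in THF at 0 °C in the presence of excess isobutyric anhydride, so that the phenoxide and the benzylic alkoxide are acylated as they are released, which comes back to the route at 12.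

Further compounds
F1 | step 6 | (2S)-2,3-dihydroxy-2-{2-(isobutyryloxy)-4-[(isobutyryloxy)methyl]phenyl}propyl acetate | CC(=O)OC[C@@](O)(CO)c1ccc(COC(=O)C(C)C)cc1OC(=O)C(C)C
F2 | step 3 | methyl 3-(benzyloxy)-4-bromobenzoate | COC(=O)c1ccc(Br)c(OCc2ccccc2)c1
F3 | step 3 | [3-(benzyloxy)-4-bromophenyl]methanol | OCc1ccc(Br)c(OCc2ccccc2)c1
F4 | step 3 | {[3-(benzyloxy)-4-bromophenyl]methoxy}triisopropylsilane | CC(C)[Si](OCc1ccc(Br)c(OCc2ccccc2)c1)(C(C)C)C(C)C
F5 | step 3 | {2-(benzyloxy)-4-[(triisopropylsilyloxy)methyl]phenyl}lithium | [Li]c1ccc(CO[Si](C(C)C)(C(C)C)C(C)C)cc1OCc1ccccc1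
F6 | step 3 | 5-{2-(benzyloxy)-4-[(triisopropylsilyloxy)methyl]phenyl}-2,2-dimethyl-1,3-dioxan-5-ol | CC1(C)OCC(O)(c2ccc(CO[Si](C(C)C)(C(C)C)C(C)C)cc2OCc2ccccc2)CO1
F7 | step 3 | 5-{2-hydroxy-4-[(triisopropylsilyloxy)methyl]phenyl}-2,2-dimethyl-1,3-dioxan-5-ol | CC1(C)OCC(O)(c2ccc(CO[Si](C(C)C)(C(C)C)C(C)C)cc2O)CO1
F8 | step 8 | 2-{2-(triisopropylsilyloxy)-4-[(triisopropylsilyloxy)methyl]phenyl}propane-1,2,3-triol | OCC(O)(CO)c1ccc(CO[Si](C(C)C)(C(C)C)C(C)C)cc1O[Si](C(C)C)(C(C)C)C(C)C
F9 | step 8 | (2R)-2,3-dihydroxy-2-{2-(triisopropylsilyloxy)-4-[(triisopropylsilyloxy)methyl]phenyl}propyl 4-methylbenzenesulfonate | OC[C@@](O)(COS(=O)(=O)c1ccc(C)cc1)c1ccc(CO[Si](C(C)C)(C(C)C)C(C)C)cc1O[Si](C(C)C)(C(C)C)C(C)C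
F10 | step 8 | (2R)-2-hydroxy-3-(tosyloxy)-2-{2-(triisopropylsilyloxy)-4-[(triisopropylsilyloxy)methyl]phenyl}propyl acetate | CC(=O)OC[C@@](O)(COS(=O)(=O)c1ccc(C)cc1)c1ccc(CO[Si](C(C)C)(C(C)C)C(C)C)cc1O[Si](C(C)C)(C(C)C)C(C)C
F11 | step 8 | {(2S)-2-{2-(triisopropylsilyloxy)-4-[(triisopropylsilyloxy)methyl]phenyl}oxiran-2-yl}methyl acetate | CC(=O)OC[C@]1(c2ccc(CO[Si](C(C)C)(C(C)C)C(C)C)cc2O[Si](C(C)C)(C(C)C)C(C)C)CO1
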